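The readings were computed from invented constants, and the scatter is random.

Count the amounts before you warm anything. In the last maple reading target and starting material add up to 99.2% of the charge, so take one starting material per target. Assume one coupling partner per target too, which alder, maple and oak leave untested, as each carried 50 mM of it. Then decide which of these flasks to charge.

| flask | starting material | coupling partner | free catalyst | temperature | remark | time |
|---|---|---|---|---|---|---|
| alder | 8 mM | 50 mM | 0.18 mM | −10 °C | run made earlier |  |
| maple | 18 mM | 50 mM | 0.18 mM | 25 °C | run made earlier |  |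
| oak | 20 mM | 50 mM | 0.21 mM | −10 °C | run made earlier |  |
| gamma | 30 mM | 12.0 mM | 0.18 mM | 40 °C |  | 1.0 h |
| delta | 12 mM | 50.0 mM | 0.18 mM | −5 °C |  | 1.0 h |
| beta | 20 mM | 50.0 mM | 0.18 mM | 25 °C |  | 1.0 h |
| epsilon | 20 mM | 12.0 mM | 0.25 mM | 55 °C |  | 1.0 h |
| alpha | 20 mM | 50.0 mM | 0.12 mM | 25 °C |  | 1.0 h |

- alder (time / h: target / %, starting material / %): 0.250: 0.4, 96.7; 0.417: 2.8, 95.9; 0.500: 3.2, 97.8; 1.00: 5.1, 93.4; 2.00: 15.5, 83.6; 3.00: 21.3, 75.4
- maple (time / min: target / %, starting material / %): 2.00: 5.3, 93.9; 6.00: 15.3, 84.8; 10.0: 24.5, 75.8; 15.0: 35.4, 63.7; 25.0: 55.3, 46.6; 30.0: 61.1, 38.1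
- oak (time / h: target / %, starting material / %): 0.250: 2.5, 98.1; 0.833: 3.9, 95.9; 1.33: 6.8, 92.5; 2.00: 11.4, 89.1; 3.00: 15.4, 81.7

(each reading ± 1 percentage point)

* ranking by amount of target, in percent of the starting material charged, from high to low, at 1.0 h (gamma / delta / beta / epsilon / alpha)
* the same order at 12 min (gamma / delta / beta / epsilon / alpha)
* the amount of target, in percent of the starting material charged of the flask you put first, at 1.0 h
* the amount of target, in percent of the starting material charged of the flask you put last, at 1.0 h



Find the limiting reagent first. Gamma gives 40.0%, which is its ceiling, the coupling partner charge over the starting material charge, and epsilon gives 60.0%. Beta and alpha charge 2.50 partner per starting material, so starting material limits them.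

Then ask whether the hour reaches the ceiling. Read the pace, or turnover frequency, from maple: 24.5% at 10.0 min is 147 /h. The average to 30.0 min reads 122 /h, so the pace in maple sags as the run goes on. At the first pace, if the smaller partner charge does not slow it, gamma would use its partner in 27.2 min and epsilon in 19.6 min, and both run warmer than maple. On that assumption, expect both at their ceilings by the hour.

At the sagged pace alpha reckons to 73.3%, while beta reckons to 110% on paper, so expect beta high but short of complete. Oak reads 4.89 /h at −10 °C, which puts delta at 7.33%. The smaller starting material charge in delta than in oak argues for less, as alder at 8 mM reads 3.16 /h, and its few extra degrees argue for more, so expect delta last.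

At 12 min the first pace gives beta 26.5% and alpha 17.6%. Gamma passes beta if heat lifts its pace 1.50 times, and the step from oak at −10 °C to maple at 25 °C spans a factor of 30.1, so I place epsilon, gamma, beta, alpha, delta, though partner order remains unknown. Charge beta for the hour, and epsilon for 12 min.

The forecast, holding gamma and epsilon “fast but capped by 12 mM partner”, gives beta > alpha > epsilon > gamma > delta at the hour, epsilon > gamma > beta > alpha > delta at 12 min, top 88% and low 10%.

The flasks give beta > alpha > epsilon > gamma > delta at the hour and epsilon > gamma > beta > alpha > delta at 12 min, with beta at 87.7% and delta at 11.0%.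

    starting material + free catalyst ⇌ catalyst intermediate A (K = 19.0 /M, k = 15.6 /M/s, Ea = 43.0 kJ/mol, ΔH = −18.0 kJ/mol)
    catalyst intermediate A → catalyst intermediate B (k = 0.326 /s, Ea = 77.0 kJ/mol)
    coupling partner + catalyst intermediate B ⇌ catalyst intermediate C (K = 55.9 /M, k = 23.0 /M/s, Ea = 52.0 kJ/mol, ΔH = 8.00 kJ/mol)
    catalyst intermediate C → free catalyst + target (k = 0.249 /s, Ea = 67.0 kJ/mol)
    (constants at 25 °C)

Gamma stands at 40.0% against its ceiling of 40.0%; at 1.00 h its coupling partner is at 0% of charge while 59.4% of the starting material remains. Take beta with its partner cut to 12.0 mM: the ceiling becomes 60.0%, and that flask ends at 57.5%.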